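**Retrosynthetic overview**
- The target is the product of a final O-debenzylation of its 3′,4′-di-O-benzyl ether. That ether is disconnected at the bond between C2 of the pyranone ring and the ipso carbon of ring B. The forward reaction is an enantioselective Pd(II)-catalysed conjugate arylation of the flat, achiral 3-acetoxy-5-hydroxy-7-methoxychromone with a protected catechol boronic acid.
- Enabling feature: in ring C the atoms O1–C2=C3–C4=O form a vinylogous ester whose β-carbon is C2, and the C4 carbonyl is further polarised by the hydrogen bond from the 5-OH of ring A. In the adduct C3–H is α to the C4 ketone, so the acetoxy-bearing C3 can settle trans to the new C2 aryl group. One operation thus makes the C–C bond, C2 (ligand control) and C3 (thermodynamic control), with the acetate already in place.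
- The 3-acetoxychromone comes from selective 3-O-acetylation of the 3-hydroxychromone, which comes from epoxidation/isomerisation of 5-hydroxy-7-methoxychromone, itself made from 2′,6′-dihydroxy-4′-methoxyacetophenone and DMF-DMA.
- Ring order: rings A and B are bought; ring C is closed first (step 1) and reaches the chromanone level, with both stereocentres, only in the key step.

Key step: step 4

Remark (assumption on the chemistry): (R)-t-BuPyOx is specified on the assumption that the facial sense of aryl delivery follows that of the same catalyst family on cyclic enones and chromones; should the sense be opposite, the enantiomeric ligand is used with no other change. Compounds 1 and 7 are taken as commercial.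

**Step 1**
Reactants: 1 1-(2,6-dihydroxy-4-methoxyphenyl)ethan-1-one
Product: 3 5-hydroxy-7-methoxy-4H-chromen-4-one, via enaminone 2 (not isolated)
Conditions: DMF-DMA (3 equiv), toluene, 95 °C; concentrate; then AcOH, 100 °C
Reagents that add atoms: N,N-dimethylformamide dimethyl acetal, COC(OC)N(C)C
Why: Condensation of the acetyl methyl group with the amide acetal gives the o-hydroxyaryl enaminone, which closes by intramolecular oxa-Michael addition and loss of dimethylamine (enaminone route to chromones), and because the two ortho hydroxyls are equivalent only one chromone can form.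

**Step 2**
Reactants: 3 5-hydroxy-7-methoxy-4H-chromen-4-one
Product: 5 3,5-dihydroxy-7-methoxy-4H-chromen-4-one, via epoxychromanone 4 (not isolated)
Conditions: DMDO (ca. 0.07 M in acetone, 2 equiv), CH2Cl2, 0 °C to rt; evaporate; then TsOH·H2O (5 mol %), CH2Cl2, rt
Reagents that add atoms: dimethyldioxirane, CC1(C)OO1
Why: Dimethyldioxirane epoxidises the enol-ether C2=C3 bond of chromones, and acid opens the epoxide at the acetal carbon C2 to an oxocarbenium ion that loses the acidic C3–H to give the 3-hydroxychromone (epoxidation–isomerisation, as in the flavone-to-flavonol conversion), while the chelated 5-OH on the carbonyl-deactivated ring A should be left alone at this temperature.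

**Step 3**
Reactants: 5 3,5-dihydroxy-7-methoxy-4H-chromen-4-one
Product: 6 5-hydroxy-7-methoxy-4-oxo-4H-chromen-3-yl acetate
Conditions: Ac2O (1.05 equiv), pyridine (2 equiv), CH2Cl2, 0 °C
Reagents that add atoms: acetic anhydride, CC(=O)OC(C)=O
Why: Chemoselective O-acylation is expected because the enolic 3-OH reacts much faster than the 5-OH, which is locked in a six-membered hydrogen bond to C4=O and is the last hydroxyl to be esterified in 5-hydroxyflavonoids.

**Step 4**
Reactants: 6 5-hydroxy-7-methoxy-4-oxo-4H-chromen-3-yl acetate; 7 [3,4-bis(benzyloxy)phenyl]boronic acid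
Product: 9 (2R,3R)-2-[3,4-bis(benzyloxy)phenyl]-5-hydroxy-7-methoxy-4-oxochroman-3-yl acetate, via enol 8 (not isolated)
Conditions: Pd(OCOCF3)2 (10 mol %), (R)-t-BuPyOx (12 mol %), NH4PF6 (30 mol %), H2O (5 equiv), 7 (2 equiv), ClCH2CH2Cl, N2, 60 °C; then CSA (10 mol %), CHCl3, rt
Reagents that add atoms: none
Why: Proposed new method: transmetalation of 7 to the cationic Pd(II)–pyridine-oxazoline complex, coordination of the C2=C3 bond of 6 and migratory insertion should place the aryl group on C2 and palladium on C3, where the C-bound enolate (chelated by the acetate carbonyl and without a syn β-hydrogen in the ring) passes to the O-bound enolate and is protonated by water to enol 8 and then at C3. The closest known reaction is the Pd(II)/pyridine-oxazoline-catalysed enantioselective conjugate addition of arylboronic acids to 3-unsubstituted chromones (flavanone synthesis); the new element is the acyloxy substituent on the acceptor's α-carbon C3, and no ring is closed. C2 is set by the ligand, which should deliver the aryl group to the Re face of C2 (priorities O1 > C3 > H). C3 is set under thermodynamic control, because its hydrogen is α to the C4 ketone and acid-mediated enolisation lets the acetoxy group settle trans-diequatorial to the aryl group without touching C2. The step needs arylation at C2 and not at C3 or C4, secured by the O1–C2=C3–C4=O polarisation reinforced by the 5-OH···O=C4 hydrogen bond. It also needs conjugate addition instead of oxidative Heck dehydrogenation and survival of the enol acetate, secured by the absence of oxidant and of a syn β-hydrogen and by the base-free medium.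

**Step 5**
Reactants: 9 (2R,3R)-2-[3,4-bis(benzyloxy)phenyl]-5-hydroxy-7-methoxy-4-oxochroman-3-yl acetate
Product: 10 3-O-acetylpadmatin
Conditions: H2 (1 atm), 10% Pd/C, EtOAc, rt
Reagents that add atoms: none
Why: Hydrogenolysis of aryl benzyl ethers over Pd/C under neutral conditions should release the catechol and toluene while the 3-acetate, the chelated ketone and both stereocentres, which are exposed to no base and no enolising medium, stay untouched.

**Compound list**
1 | 1-(2,6-dihydroxy-4-methoxyphenyl)ethan-1-one (2′,6′-dihydroxy-4′-methoxyacetophenone) | CC(=O)c1c(O)cc(OC)cc1O | starting material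
2 | (E)-1-(2,6-dihydroxy-4-methoxyphenyl)-3-(dimethylamino)prop-2-en-1-one | CN(C)/C=C/C(=O)c1c(O)cc(OC)cc1O | intermediate
3 | 5-hydroxy-7-methoxy-4H-chromen-4-one | COc1cc(O)c2c(c1)occc2=O | intermediate
4 | rac-5-hydroxy-7-methoxy-2,3-epoxychroman-4-one (cis-fused oxirane, one enantiomer drawn) | COc1cc(O)c2c(c1)O[C@@H]1O[C@@H]1C2=O | intermediate
5 | 3,5-dihydroxy-7-methoxy-4H-chromen-4-one | COc1cc(O)c2c(c1)occ(O)c2=O | intermediate
6 | 5-hydroxy-7-methoxy-4-oxo-4H-chromen-3-yl acetate | COc1cc(O)c2c(c1)occ(OC(C)=O)c2=O | intermediate
7 | [3,4-bis(benzyloxy)phenyl]boronic acid | OB(O)c1ccc(OCc2ccccc2)c(OCc2ccccc2)c1 | starting material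
8 | (2R)-2-[3,4-bis(benzyloxy)phenyl]-4,5-dihydroxy-7-methoxy-2H-chromen-3-yl acetate (enol) | COc1cc(O)c2c(c1)O[C@H](c1ccc(OCc3ccccc3)c(OCc3ccccc3)c1)C(OC(C)=O)=C2O | intermediate
9 | (2R,3R)-2-[3,4-bis(benzyloxy)phenyl]-5-hydroxy-7-methoxy-4-oxochroman-3-yl acetate | COc1cc(O)c2c(c1)O[C@H](c1ccc(OCc3ccccc3)c(OCc3ccccc3)c1)[C@@H](OC(C)=O)C2=O | intermediate
10 | 3-O-acetylpadmatin, (2R,3R)-2-(3,4-dihydroxyphenyl)-5-hydroxy-7-methoxy-4-oxochroman-3-yl acetate | COc1cc(O)c2c(c1)O[C@H](c1ccc(O)c(O)c1)[C@@H](OC(C)=O)C2=O | target

**Step count and risks**
Total step count: 5. Longest linear sequence: 5 steps (1 to 10); boronic acid 7 enters in step 4.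

Steps most likely to fail:

1. Step 4 (proposed new method). Migratory insertion into the trisubstituted, donor-substituted C2=C3 bond may be slow, so that protodeboronation of 7 or hydrolysis of the enol acetate wins. The C3 substituent next to the metal may also erode facial selectivity, and ring opening during the C3 equilibration would erode the C2 configuration. The fallback uses known chemistry, sets out from 3 and comes back at 9. Chromone 3 is arylated with 7 under the same Pd/(R)-t-BuPyOx conditions, the established conjugate addition to 3-unsubstituted chromones, to give (2S)-2-[3,4-bis(benzyloxy)phenyl]-5-hydroxy-7-methoxychroman-4-one F1. Soft enolisation (TMSOTf, Et3N, CH2Cl2, 0 °C) then gives (2S)-2-[3,4-bis(benzyloxy)phenyl]-7-methoxy-4,5-bis(trimethylsilyloxy)-2H-chromene F2. Rubottom oxidation (DMDO, acetone/CH2Cl2, −40 °C; then aqueous citric acid, THF), which should occur anti to the C2 aryl group, gives the trans-dihydroflavonol (2R,3R)-2-[3,4-bis(benzyloxy)phenyl]-3,5-dihydroxy-7-methoxychroman-4-one F3. Acetylation of the secondary 3-OH (Ac2O, pyridine, CH2Cl2, 0 °C; the chelated 5-OH reacts last) returns to 9.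

2. Step 2. The electrophilic oxidant may attack the electron-rich phenolic ring A in competition with the deactivated C2=C3 bond, or the labile epoxide may be hydrolysed before it isomerises. The fallback avoids electrophilic oxygen transfer, sets out from enaminone 2 (isolated after the first stage of step 1) and comes back at 5. Iodocyclisation (I2, CHCl3, rt) gives 5-hydroxy-3-iodo-7-methoxy-4H-chromen-4-one F4. Miyaura borylation (B2pin2, PdCl2(dppf), KOAc, dioxane, 80 °C) gives 5-hydroxy-7-methoxy-3-(4,4,5,5-tetramethyl-1,3,2-dioxaborolan-2-yl)-4H-chromen-4-one F5. Oxidation of the C–B bond (NaBO3·4H2O, THF/H2O, rt) gives 5.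

3. Step 5. Over-reduction is possible (hydrogenolytic opening of the benzylic C2–O1 bond or reduction of the C4 carbonyl), as is incomplete removal of the second benzyl group. The fallback gives up reduction: it sets out from 9 and comes back at 10 by Lewis-acid debenzylation with a cation scavenger (BCl3, pentamethylbenzene, CH2Cl2, −78 °C; then MeOH/aqueous NaHCO3). The benzyl groups leave as benzyl cations trapped by the scavenger, and the acetate and the 7-methyl ether should survive at this temperature. No new compound is made on the way.

**Further compounds**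
F1 | step 4 | (2S)-2-[3,4-bis(benzyloxy)phenyl]-5-hydroxy-7-methoxychroman-4-one | COc1cc(O)c2c(c1)O[C@H](c1ccc(OCc3ccccc3)c(OCc3ccccc3)c1)CC2=O
F2 | step 4 | (2S)-2-[3,4-bis(benzyloxy)phenyl]-7-methoxy-4,5-bis(trimethylsilyloxy)-2H-chromene | COc1cc(O[Si](C)(C)C)c2c(c1)O[C@H](c1ccc(OCc3ccccc3)c(OCc3ccccc3)c1)C=C2O[Si](C)(C)C
F3 | step 4 | (2R,3R)-2-[3,4-bis(benzyloxy)phenyl]-3,5-dihydroxy-7-methoxychroman-4-one | COc1cc(O)c2c(c1)O[C@H](c1ccc(OCc3ccccc3)c(OCc3ccccc3)c1)[C@@H](O)C2=O
F4 | step 2 | 5-hydroxy-3-iodo-7-methoxy-4H-chromen-4-one | COc1cc(O)c2c(c1)occ(I)c2=O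
F5 | step 2 | 5-hydroxy-7-methoxy-3-(4,4,5,5-tetramethyl-1,3,2-dioxaborolan-2-yl)-4H-chromen-4-one | COc1cc(O)c2c(c1)occ(B3OC(C)(C)C(C)(C)O3)c2=O
F0 | step 5 | none | none
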